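**Retrosynthetic overview**

1. The target is a primary ester between a ring-A cyclohexane (C1 CO2H, C2 tertiary OH and CH2O, C5 isopropyl, C6 acrylic acid arm) and the side-chain acid of the ring-B butenolide. Cutting the CH2O–C(=O) bond (Yamaguchi) gives A-alcohol 14 and B-acid 16, both made from one monomer 13.
2. The fused butenolide of ring B is the dehydrated, lactonised form of the same ring-A β-hydroxy ester. Both (E)-2-(hydroxymethyl)acrylate arms come from cross-metathesis on a C6 vinyl group.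
3. Enabling feature: in ring A the tertiary carbinol C2 is β to the C1 carboxyl (aldol relationship), and C6 carries an alkenyl group β to the same carboxyl (1,4-addition relationship). The C1–C2 bond and three contiguous stereocentres can therefore come from one conjugate vinylation/aldol cyclisation of the acyclic keto-enal 6.
4. Keto-enal 6 comes from 3-methylbutanal and a silyloxymethyl vinyl ketone by an organocatalytic Michael addition (sets the isopropyl centre) and a formyl Wittig olefination.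
5. Ring order: carbocycle of ring A (step 5, which also supplies the carbocycle of ring B), lactone of ring B (step 12), ester union (step 13), deprotection.

Key step: step 5

Remark: tert-butyl 2-(hydroxymethyl)acrylate 11 is taken as purchasable (otherwise one Baylis–Hillman step from tert-butyl acrylate and formaldehyde); TBS = tert-butyldimethylsilyl, TBDPS = tert-butyldiphenylsilyl; ring-A locants are C1 (carbonyl-bearing), C2 (carbinol), C5 (isopropyl), C6 (alkenyl).

**Route**

Step 1
Reactants: 1 (tert-butyldimethylsilyloxy)acetaldehyde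
Product: 2 rac-1-(TBS-oxy)but-3-en-2-ol
Conditions: CH2=CHMgBr, THF, −78 °C; aq. NH4Cl
Reagents that add atoms: CH2=CHMgBr (vinylmagnesium bromide), C=C[Mg]Br
Why: Grignard 1,2-addition to the aldehyde; the racemic carbinol centre is erased in step 2.

Step 2
Reactants: 2 rac-1-(TBS-oxy)but-3-en-2-ol
Product: 3 1-(TBS-oxy)but-3-en-2-one
Conditions: Dess–Martin periodinane, NaHCO3, CH2Cl2, 0 °C; used at once
Reagents that add atoms: none
Why: Dess–Martin oxidation of the allylic alcohol is neutral and should leave the silyl ether and the polymerisable vinyl ketone intact.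

Step 3
Reactants: 3 1-(TBS-oxy)but-3-en-2-one; 4 3-methylbutanal
Product: 5 (R)-6-(TBS-oxy)-2-isopropyl-5-oxohexanal
Conditions: (R)-2-(methoxydiphenylmethyl)pyrrolidine (5 mol %), ethyl 3,4-dihydroxybenzoate (20 mol %), neat, 4 °C
Reagents that add atoms: none
Why: Enamine-catalysed Michael addition of an aldehyde to a vinyl ketone; the diarylmethyl group shields one face of the (E)-enamine so the enone should add to give the (R) centre, the isopropyl-bearing carbon of both rings.

Step 4
Reactants: 5 (R)-6-(TBS-oxy)-2-isopropyl-5-oxohexanal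
Product: 6 (R,E)-8-(TBS-oxy)-4-isopropyl-7-oxooct-2-enal
Conditions: Ph3P=CHCHO (1.1 equiv), toluene, 70 °C
Reagents that add atoms: (triphenylphosphoranylidene)acetaldehyde, O=CC=P(c1ccccc1)(c1ccccc1)c1ccccc1
Why: Wittig olefination with the stabilised formyl ylide should attack only the aldehyde (not the ketone), give the (E)-enal, and be neutral enough to keep the α-centre.

Step 5
Reactants: 6 (R,E)-8-(TBS-oxy)-4-isopropyl-7-oxooct-2-enal
Product: 8 (1S,2S,5R,6R)-2-((TBS-oxy)methyl)-2-hydroxy-5-isopropyl-6-vinylcyclohexane-1-carbaldehyde, via rhodium enolate 7 (not isolated)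
Conditions: vinylboronic acid pinacol ester (2 equiv), [RhCl(C2H4)2]2 (2.5 mol %), (S,S)-2,5-diphenylbicyclo[2.2.2]octa-2,5-diene (5.5 mol %), KOH (0.1 equiv), 1,4-dioxane/H2O 10:1, 30 °C
Reagents that add atoms: vinylboronic acid pinacol ester, C=CB1OC(C)(C)C(C)(C)O1
Why: Proposed new method: transmetalation gives a vinyl complex of monovalent rhodium that adds 1,4 to the s-trans enal, and the resulting O-bound (E)-enolate 7 is trapped by the tethered, inductively activated α-silyloxy ketone in a 6-(enolexo)-exo-trig aldol before hydrolysis of the rhodium aldolate regenerates Rh–OH; the closest known reaction type is the rhodium-catalysed conjugate addition/aldol cyclisation of enone–ketones with arylboronic acids, extended here to an enal donor and a vinylboronate. The diene ligand should fix C6 by Re-face delivery of vinyl to the β-carbon (catalyst control over the weak bias of the neighbouring isopropyl centre; the ligand antipode is used if the sense proves opposite) and should suppress 1,2-addition. In the chair Zimmerman–Traxler arrangement with isopropyl and vinyl equatorial, rhodium bridges the enolate oxygen, which in an (E)-enolate points away from the forming ring, so the ketone oxygen is held equatorial and CH2OTBS is forced axial, giving OH trans and CH2O cis to the formyl group at C2. C1 should end with the formyl group equatorial, either directly or by epimerisation of this enolisable centre under the basic conditions. The step needs the aldol to outrun protonation of the enolate, E1cB dehydration and base-induced Michael addition of the ketone enolate, which the six-membered closure, the low temperature and the substoichiometric base should secure.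

Step 6
Reactants: 8 (1S,2S,5R,6R)-2-((TBS-oxy)methyl)-2-hydroxy-5-isopropyl-6-vinylcyclohexane-1-carbaldehyde
Product: 9 (1S,2S,5R,6R)-2-((TBS-oxy)methyl)-2-hydroxy-5-isopropyl-6-vinylcyclohexane-1-carboxylic acid
Conditions: NaClO2, NaH2PO4, 2-methyl-2-butene, t-BuOH/H2O, 0 °C to rt
Reagents that add atoms: NaClO2 (sodium chlorite), [Na+].[O-]Cl=O
Why: Pinnick oxidation converts the aldehyde to the acid without touching the vinyl group (hypochlorite scavenged) or the β-hydroxy centre.

Step 7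
Reactants: 9 (1S,2S,5R,6R)-2-((TBS-oxy)methyl)-2-hydroxy-5-isopropyl-6-vinylcyclohexane-1-carboxylic acid
Product: 10 tert-butyl (1S,2S,5R,6R)-2-((TBS-oxy)methyl)-2-hydroxy-5-isopropyl-6-vinylcyclohexane-1-carboxylate
Conditions: t-BuOC(=NH)CCl3, CH2Cl2/cyclohexane, rt
Reagents that add atoms: tert-butyl 2,2,2-trichloroacetimidate, CC(C)(C)OC(=N)C(Cl)(Cl)Cl
Why: Imidate tert-butylation is selective for the carboxylic acid over the tertiary alcohol, and the bulky ester later resists lactonisation onto the neighbouring CH2OH.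

Step 8
Reactants: 11 tert-butyl 2-(hydroxymethyl)acrylate
Product: 12 tert-butyl 2-((TBDPS-oxy)methyl)acrylate
Conditions: TBDPSCl, imidazole, CH2Cl2, 0 °C to rt
Reagents that add atoms: tert-butyl(chloro)diphenylsilane, CC(C)(C)[Si](Cl)(c1ccccc1)c1ccccc1
Why: Standard silylation of a primary allylic alcohol gives an acid-robust ether.

Step 9
Reactants: 10 tert-butyl (1S,2S,5R,6R)-2-((TBS-oxy)methyl)-2-hydroxy-5-isopropyl-6-vinylcyclohexane-1-carboxylate; 12 tert-butyl 2-((TBDPS-oxy)methyl)acrylate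
Product: 13 tert-butyl (1S,2S,5R,6S)-6-[(E)-3-tert-butoxy-2-((TBDPS-oxy)methyl)-3-oxoprop-1-en-1-yl]-2-((TBS-oxy)methyl)-2-hydroxy-5-isopropylcyclohexane-1-carboxylate
Conditions: second-generation Hoveyda–Grubbs catalyst [RuCl2(H2IMes)(=CH-C6H4-2-OiPr)] (10 mol %), 12 (4 equiv), toluene, 80 °C, argon sweep
Reagents that add atoms: none
Why: Olefin cross-metathesis of a monosubstituted alkene with a 1,1-disubstituted acrylate should give the trisubstituted enoate with the ring carbon trans to the ester, the thermodynamically preferred (E) geometry.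

Step 10
Reactants: 13 tert-butyl (1S,2S,5R,6S)-6-[(E)-3-tert-butoxy-2-((TBDPS-oxy)methyl)-3-oxoprop-1-en-1-yl]-2-((TBS-oxy)methyl)-2-hydroxy-5-isopropylcyclohexane-1-carboxylate
Product: 14 tert-butyl (1S,2S,5R,6S)-6-[(E)-3-tert-butoxy-2-((TBDPS-oxy)methyl)-3-oxoprop-1-en-1-yl]-2-hydroxy-2-(hydroxymethyl)-5-isopropylcyclohexane-1-carboxylate
Conditions: camphorsulfonic acid (10 mol %), MeOH/CH2Cl2 1:1, 0 °C
Reagents that add atoms: none
Why: Acid-catalysed methanolysis should remove the TBS ether far faster than the TBDPS ether while leaving both tert-butyl esters.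

Step 11
Reactants: 13 tert-butyl (1S,2S,5R,6S)-6-[(E)-3-tert-butoxy-2-((TBDPS-oxy)methyl)-3-oxoprop-1-en-1-yl]-2-((TBS-oxy)methyl)-2-hydroxy-5-isopropylcyclohexane-1-carboxylate
Product: 15 tert-butyl (5R,6S)-6-[(E)-3-tert-butoxy-2-((TBDPS-oxy)methyl)-3-oxoprop-1-en-1-yl]-2-((TBS-oxy)methyl)-5-isopropylcyclohex-1-ene-1-carboxylate
Conditions: Burgess reagent (3 equiv), toluene, 60 °C
Reagents that add atoms: none
Why: Burgess dehydration (syn elimination through the sulfamate) should remove the tertiary OH together with the cis, acidic C1–H to give the conjugated tetrasubstituted enoate, erasing the two stereocentres ring B does not have.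

Step 12
Reactants: 15 tert-butyl (5R,6S)-6-[(E)-3-tert-butoxy-2-((TBDPS-oxy)methyl)-3-oxoprop-1-en-1-yl]-2-((TBS-oxy)methyl)-5-isopropylcyclohex-1-ene-1-carboxylate
Product: 16 (E)-2-((TBDPS-oxy)methyl)-3-[(6R,7S)-6-isopropyl-1-oxo-1,3,4,5,6,7-hexahydroisobenzofuran-7-yl]acrylic acid
Conditions: TFA/CH2Cl2 1:3, H2O (2 equiv), 0 °C to rt
Reagents that add atoms: none
Why: Acidolysis cleaves both tert-butyl esters and the allylic TBS ether, and the freed CH2OH, held cis to the ring carboxyl by the tetrasubstituted alkene, should lactonise to the butenolide while the TBDPS ether survives.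

Step 13
Reactants: 14 tert-butyl (1S,2S,5R,6S)-6-[(E)-3-tert-butoxy-2-((TBDPS-oxy)methyl)-3-oxoprop-1-en-1-yl]-2-hydroxy-2-(hydroxymethyl)-5-isopropylcyclohexane-1-carboxylate; 16 (E)-2-((TBDPS-oxy)methyl)-3-[(6R,7S)-6-isopropyl-1-oxo-1,3,4,5,6,7-hexahydroisobenzofuran-7-yl]acrylic acid
Product: 17 tert-butyl (1S,2S,5R,6S)-6-[(E)-3-tert-butoxy-2-((TBDPS-oxy)methyl)-3-oxoprop-1-en-1-yl]-2-hydroxy-5-isopropyl-2-[({(E)-2-((TBDPS-oxy)methyl)-3-[(6R,7S)-6-isopropyl-1-oxo-1,3,4,5,6,7-hexahydroisobenzofuran-7-yl]acryloyl}oxy)methyl]cyclohexane-1-carboxylate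
Conditions: 16, 2,4,6-Cl3C6H2COCl, Et3N, THF, rt; then 14, DMAP, toluene, rt
Reagents that add atoms: none
Why: Yamaguchi esterification should acylate only the primary alcohol of 14, as the tertiary alcohol is unreactive and the tert-butyl ester blocks lactonisation.

Step 14
Reactants: 17 tert-butyl (1S,2S,5R,6S)-6-[(E)-3-tert-butoxy-2-((TBDPS-oxy)methyl)-3-oxoprop-1-en-1-yl]-2-hydroxy-5-isopropyl-2-[({(E)-2-((TBDPS-oxy)methyl)-3-[(6R,7S)-6-isopropyl-1-oxo-1,3,4,5,6,7-hexahydroisobenzofuran-7-yl]acryloyl}oxy)methyl]cyclohexane-1-carboxylate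
Product: 18 tert-butyl (1S,2S,5R,6S)-6-[(E)-3-tert-butoxy-2-(hydroxymethyl)-3-oxoprop-1-en-1-yl]-2-hydroxy-2-[({(E)-2-(hydroxymethyl)-3-[(6R,7S)-6-isopropyl-1-oxo-1,3,4,5,6,7-hexahydroisobenzofuran-7-yl]acryloyl}oxy)methyl]-5-isopropylcyclohexane-1-carboxylate
Conditions: HF·pyridine, pyridine, THF, 0 °C to rt
Reagents that add atoms: none
Why: Buffered fluoride desilylation removes both TBDPS ethers without touching the esters, the lactone or the tert-butyl groups.

Step 15
Reactants: 18 tert-butyl (1S,2S,5R,6S)-6-[(E)-3-tert-butoxy-2-(hydroxymethyl)-3-oxoprop-1-en-1-yl]-2-hydroxy-2-[({(E)-2-(hydroxymethyl)-3-[(6R,7S)-6-isopropyl-1-oxo-1,3,4,5,6,7-hexahydroisobenzofuran-7-yl]acryloyl}oxy)methyl]-5-isopropylcyclohexane-1-carboxylate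
Product: 19 (1S,2S,5R,6S)-6-[(E)-2-carboxy-3-hydroxyprop-1-en-1-yl]-2-hydroxy-2-[({(E)-2-(hydroxymethyl)-3-[(6R,7S)-6-isopropyl-1-oxo-1,3,4,5,6,7-hexahydroisobenzofuran-7-yl]acryloyl}oxy)methyl]-5-isopropylcyclohexane-1-carboxylic acid (target)
Conditions: TFA/CH2Cl2 1:3, anisole, 0 °C; evaporation
Reagents that add atoms: none
Why: Acidolysis of the two tert-butyl esters (loss of 2-methylpropene) is non-hydrolytic, so the inter-unit ester, the butenolide and all stereocentres should be retained.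

**Compound list**

1 | (tert-butyldimethylsilyloxy)acetaldehyde | O=CCO[Si](C)(C)C(C)(C)C | starting material
2 | rac-1-(TBS-oxy)but-3-en-2-ol | C=CC(O)CO[Si](C)(C)C(C)(C)C | intermediate
3 | 1-(TBS-oxy)but-3-en-2-one | C=CC(=O)CO[Si](C)(C)C(C)(C)C | intermediate
4 | 3-methylbutanal | CC(C)CC=O | starting material
5 | (R)-6-(TBS-oxy)-2-isopropyl-5-oxohexanal | O=C[C@@H](C(C)C)CCC(=O)CO[Si](C)(C)C(C)(C)C | intermediate
6 | (R,E)-8-(TBS-oxy)-4-isopropyl-7-oxooct-2-enal | O=C/C=C/[C@@H](C(C)C)CCC(=O)CO[Si](C)(C)C(C)(C)C | intermediate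
7 | rhodium (E)-enolate of (3R,4R)-8-(TBS-oxy)-4-isopropyl-7-oxo-3-vinyloctanal (diene ligand not drawn) | CC(C)[C@@H](CCC(=O)CO[Si](C)(C)C(C)(C)C)[C@H](/C=C/O[Rh])C=C | intermediate
8 | (1S,2S,5R,6R)-2-((TBS-oxy)methyl)-2-hydroxy-5-isopropyl-6-vinylcyclohexane-1-carbaldehyde | CC(C)[C@H]1CC[C@@](O)(CO[Si](C)(C)C(C)(C)C)[C@@H](C=O)[C@@H]1C=C | intermediate
9 | (1S,2S,5R,6R)-2-((TBS-oxy)methyl)-2-hydroxy-5-isopropyl-6-vinylcyclohexane-1-carboxylic acid | CC(C)[C@H]1CC[C@@](O)(CO[Si](C)(C)C(C)(C)C)[C@@H](C(=O)O)[C@@H]1C=C | intermediate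
10 | tert-butyl (1S,2S,5R,6R)-2-((TBS-oxy)methyl)-2-hydroxy-5-isopropyl-6-vinylcyclohexane-1-carboxylate | CC(C)[C@H]1CC[C@@](O)(CO[Si](C)(C)C(C)(C)C)[C@@H](C(=O)OC(C)(C)C)[C@@H]1C=C | intermediate
11 | tert-butyl 2-(hydroxymethyl)acrylate | C=C(CO)C(=O)OC(C)(C)C | starting material
12 | tert-butyl 2-((TBDPS-oxy)methyl)acrylate | C=C(CO[Si](c1ccccc1)(c1ccccc1)C(C)(C)C)C(=O)OC(C)(C)C | intermediate
13 | tert-butyl (1S,2S,5R,6S)-6-[(E)-3-tert-butoxy-2-((TBDPS-oxy)methyl)-3-oxoprop-1-en-1-yl]-2-((TBS-oxy)methyl)-2-hydroxy-5-isopropylcyclohexane-1-carboxylate | CC(C)[C@H]1CC[C@@](O)(CO[Si](C)(C)C(C)(C)C)[C@@H](C(=O)OC(C)(C)C)[C@@H]1/C=C(\CO[Si](c1ccccc1)(c1ccccc1)C(C)(C)C)C(=O)OC(C)(C)C | intermediate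
14 | tert-butyl (1S,2S,5R,6S)-6-[(E)-3-tert-butoxy-2-((TBDPS-oxy)methyl)-3-oxoprop-1-en-1-yl]-2-hydroxy-2-(hydroxymethyl)-5-isopropylcyclohexane-1-carboxylate | CC(C)[C@H]1CC[C@@](O)(CO)[C@@H](C(=O)OC(C)(C)C)[C@@H]1/C=C(\CO[Si](c1ccccc1)(c1ccccc1)C(C)(C)C)C(=O)OC(C)(C)C | intermediate
15 | tert-butyl (5R,6S)-6-[(E)-3-tert-butoxy-2-((TBDPS-oxy)methyl)-3-oxoprop-1-en-1-yl]-2-((TBS-oxy)methyl)-5-isopropylcyclohex-1-ene-1-carboxylate | CC(C)[C@H]1CCC(CO[Si](C)(C)C(C)(C)C)=C(C(=O)OC(C)(C)C)[C@@H]1/C=C(\CO[Si](c1ccccc1)(c1ccccc1)C(C)(C)C)C(=O)OC(C)(C)C | intermediate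
16 | (E)-2-((TBDPS-oxy)methyl)-3-[(6R,7S)-6-isopropyl-1-oxo-1,3,4,5,6,7-hexahydroisobenzofuran-7-yl]acrylic acid | OC(=O)/C(=C/[C@H]1C2=C(CC[C@@H]1C(C)C)COC2=O)CO[Si](c1ccccc1)(c1ccccc1)C(C)(C)C | intermediate
17 | fully protected dimer: di-tert-butyl ester, bis-TBDPS ether of the target | CC(C)[C@H]1CC[C@@](O)(COC(=O)/C(=C/[C@H]2C3=C(CC[C@@H]2C(C)C)COC3=O)CO[Si](c2ccccc2)(c2ccccc2)C(C)(C)C)[C@@H](C(=O)OC(C)(C)C)[C@@H]1/C=C(\CO[Si](c1ccccc1)(c1ccccc1)C(C)(C)C)C(=O)OC(C)(C)C | intermediate
18 | di-tert-butyl ester of the target | CC(C)[C@H]1CC[C@@](O)(COC(=O)/C(=C/[C@H]2C3=C(CC[C@@H]2C(C)C)COC3=O)CO)[C@@H](C(=O)OC(C)(C)C)[C@@H]1/C=C(\CO)C(=O)OC(C)(C)C | intermediate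
19 | (1S,2S,5R,6S)-6-[(E)-2-carboxy-3-hydroxyprop-1-en-1-yl]-2-hydroxy-2-[({(E)-2-(hydroxymethyl)-3-[(6R,7S)-6-isopropyl-1-oxo-1,3,4,5,6,7-hexahydroisobenzofuran-7-yl]acryloyl}oxy)methyl]-5-isopropylcyclohexane-1-carboxylic acid | CC(C)[C@H]1CC[C@@](O)(COC(=O)/C(=C/[C@H]2C3=C(CC[C@@H]2C(C)C)COC3=O)CO)[C@@H](C(=O)O)[C@@H]1/C=C(\CO)C(=O)O | target

**Step count and risks**

Total step count: 15. Longest linear sequence: 13 steps (steps 1–7, 9, 11–15).

Steps most likely to fail:

1. Step 5 (bears the label). What may go wrong: protonation of the rhodium enolate before ring closure; loss of facial control at the ketone through a non-bridged transition state; E1cB dehydration of the β-hydroxy aldehyde; base-induced Michael addition of the ketone enolate to the enal. The fallback uses known chemistry in two operations and sets out from 6. A Hayashi–Miyaura 1,4-vinylation with the same rhodium/diene catalyst is run in MeOH/H2O, where proton transfer to the enolate should outrun the aldol, to give the open-chain (3R,4R)-8-(TBS-oxy)-4-isopropyl-7-oxo-3-vinyloctanal F1. L-Proline (DMSO, rt) then closes F1 by a 6-enolexo aldolisation, in which the (E)-enamine and its carboxylic acid hold the ketone oxygen in the same equatorial position. The fallback returns to the route at 8.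

2. Step 9. What may go wrong: slow initiation at the hindered, doubly flanked vinyl group; consumption of the catalyst by the electron-poor acrylate; incomplete E selectivity. The fallback sets out from 10. Ozonolysis (O3, CH2Cl2/MeOH, −78 °C; Me2S) gives the ring aldehyde tert-butyl (1S,2S,5R,6R)-2-((TBS-oxy)methyl)-6-formyl-2-hydroxy-5-isopropylcyclohexane-1-carboxylate F2. Aldol addition of the lithium enolate of tert-butyl 3-(TBDPS-oxy)propanoate (LDA, THF, −78 °C) gives the β-hydroxy ester F3 as a diastereomer mixture. Mesylation of the new secondary alcohol (MsCl, Et3N) gives the mesylate F4, and DBU-induced E1cB elimination gives the thermodynamically preferred (E)-enoate. The fallback returns to the route at 13.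

3. Step 11. What may go wrong: elimination towards C3 or towards the exocyclic CH2OTBS group instead of the acidic C1–H; ionisation of the tertiary sulfamate. The fallback sets out from 14. TFA/CH2Cl2 cleaves both tert-butyl esters and lactonises the cis hydroxy acid to the cis-fused hydroxy lactone acid F5 (stereocentres as in 14, TBDPS retained). Trifluoroacetylation of the tertiary alcohol (TFAA, pyridine; aqueous work-up) gives the trifluoroacetate F6. DBU then expels trifluoroacetate by an E1cB pathway through the lactone enolate to give the butenolide. The fallback returns to the route at 16.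

**Further compounds**

F1 | step 5 | (3R,4R)-8-(TBS-oxy)-4-isopropyl-7-oxo-3-vinyloctanal | CC(C)[C@@H](CCC(=O)CO[Si](C)(C)C(C)(C)C)[C@H](CC=O)C=C
F2 | step 9 | tert-butyl (1S,2S,5R,6R)-2-((TBS-oxy)methyl)-6-formyl-2-hydroxy-5-isopropylcyclohexane-1-carboxylate | CC(C)[C@H]1CC[C@@](O)(CO[Si](C)(C)C(C)(C)C)[C@@H](C(=O)OC(C)(C)C)[C@@H]1C=O
F3 | step 9 | aldol adduct of F2 with tert-butyl 3-(TBDPS-oxy)propanoate (β-hydroxy ester, diastereomer mixture) | CC(C)[C@H]1CC[C@@](O)(CO[Si](C)(C)C(C)(C)C)[C@@H](C(=O)OC(C)(C)C)[C@@H]1C(O)C(CO[Si](c1ccccc1)(c1ccccc1)C(C)(C)C)C(=O)OC(C)(C)C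
F4 | step 9 | secondary mesylate of F3 | CC(C)[C@H]1CC[C@@](O)(CO[Si](C)(C)C(C)(C)C)[C@@H](C(=O)OC(C)(C)C)[C@@H]1C(OS(C)(=O)=O)C(CO[Si](c1ccccc1)(c1ccccc1)C(C)(C)C)C(=O)OC(C)(C)C
F5 | step 11 | cis-fused 3a-hydroxy lactone acid (ring-A lactone, side-chain acid free, TBDPS ether) | CC(C)[C@H]1CC[C@@]2(O)COC(=O)[C@H]2[C@@H]1/C=C(\CO[Si](c1ccccc1)(c1ccccc1)C(C)(C)C)C(=O)O
F6 | step 11 | tertiary trifluoroacetate of F5 | CC(C)[C@H]1CC[C@@]2(OC(=O)C(F)(F)F)COC(=O)[C@H]2[C@@H]1/C=C(\CO[Si](c1ccccc1)(c1ccccc1)C(C)(C)C)C(=O)O
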